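**Plan**

- Retrosynthesis: the lactone C–O bond of the seven-membered depsidone ring is cut first (ring A carboxyl from O-6 of the chromanone ring B). Next comes the diaryl ether bond between O-7 and ring A. Last, in the pyranone ring, the bonds C-3–C-2 and O-1–C-8a are cut, which gives acetone and an ortho-fluoroaryl methyl ketone.
- Enabling feature: the C-4 carbonyl is alpha to C-3 and ortho to C-8a. One carbonyl therefore makes C-3 an enolate donor towards acetone and makes C-8a–F an SNAr site for the aldolate oxygen. Acetone supplies C-2, both methyl groups and O-1, so ring B can start as a simple fluorocatechol.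
- Forward order: ring B ketone from 4-fluoro-2-methylphenol, then the pyranone ring by an aldol/SNAr cascade, then O-7 is freed. Ring A is built with fluorine between CHO and ester. The diaryl ether is made by SNAr, the ethers and ester are cleaved, and the lactone ring closes last.
- Stereochemistry: the target has no stereocentre (C-2 carries two methyl groups), so none has to be set.

Key step: step 5

Remark: ring B positions are numbered as in chroman-4-one (O-1, C-2, C-3, C-4, C-4a, C-5 to C-8, C-8a); ring A is the formyl-bearing ring; compounds 1, 7 and 12 are taken as purchasable.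

**Route**

Step 1
Reactants: 1 4-fluoro-2-methylphenol
Product: 2 5-fluoro-2-hydroxy-3-methylbenzaldehyde
Conditions: MgCl2, Et3N, (CH2O)n, MeCN, reflux; aqueous HCl work-up
Reagents that add atoms: paraformaldehyde (as formaldehyde), C=O
Why: The magnesium phenoxide should deliver formaldehyde to the only free ortho position and a second formaldehyde should take the hydride from the benzylic alkoxide (Casnati–Skattebøl ortho-formylation), so the aldehyde enters next to the hydroxyl group only.

Step 2
Reactants: 2 5-fluoro-2-hydroxy-3-methylbenzaldehyde
Product: 4 5-fluoro-3-methylbenzene-1,2-diol, via aryl formate 3 (not isolated)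
Conditions: 30% H2O2, NaOH, THF–H2O, 0 °C to rt, under N2; aqueous HCl work-up
Reagents that add atoms: hydrogen peroxide, OO
Why: Dakin oxidation: hydroperoxide adds to the ortho-hydroxy aldehyde, the electron-rich aryl group migrates to oxygen and the formate 3 is hydrolysed in the same flask to the catechol.

Step 3
Reactants: 4 5-fluoro-3-methylbenzene-1,2-diol
Product: 5 5-fluoro-1,2-dimethoxy-3-methylbenzene
Conditions: MeI, K2CO3, acetone, reflux, under N2
Reagents that add atoms: iodomethane, CI
Why: Williamson O-methylation of both phenoxides should be clean because the ring carries no other nucleophilic site under carbonate.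

Step 4
Reactants: 5 5-fluoro-1,2-dimethoxy-3-methylbenzene
Product: 6 1-(6-fluoro-3,4-dimethoxy-2-methylphenyl)ethan-1-one
Conditions: AcCl, AlCl3 (1.1 equiv), CH2Cl2, 0 °C
Reagents that add atoms: acetyl chloride, CC(=O)Cl
Why: Friedel–Crafts acylation should go para to the unhindered, in-plane C-1 methoxy group (the C-2 methoxy is twisted by its two neighbours and donates less), which places the acetyl group between fluorine and methyl.

Step 5
Reactants: 6 1-(6-fluoro-3,4-dimethoxy-2-methylphenyl)ethan-1-one; 7 acetone
Product: 10 6,7-dimethoxy-2,2,5-trimethylchroman-4-one, via potassium enolate 8 (not isolated), via potassium aldolate 9 (not isolated)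
Conditions: KN(SiMe3)2 (1.1 equiv), THF, −78 °C; acetone (10 equiv), −78 °C; then 18-crown-6, −78 °C to 40 °C
Reagents that add atoms: none
Why: Proposed new method: the potassium enolate 8 adds to acetone to give the tertiary aldolate 9 (C-3–C-2 bond), and the alkoxide of 9 then attacks the fluorine-bearing carbon ortho to the ketone and expels fluoride through a Meisenheimer anion (O-1–C-8a bond); the aldol addition is reversible, and the irreversible loss of KF should drain the equilibrium. The closest known reaction types are the base-mediated ring closure of alkoxides onto ortho-fluoroaryl ketones and the domino Michael–SNAr annulations of ortho-fluoroaryl enones. The pyranone ring closes in a 6-exo-trig mode at the aromatic carbon by addition–elimination. No stereocentre is formed, because C-2 carries two methyl groups. The step needs O-arylation within the molecule to outrun retro-aldol loss, dehydration to the enone and attack by outside nucleophiles; this is secured by the single fluorine held ortho to the carbonyl that both acidifies C-3 and stabilises the Meisenheimer anion, by the six-membered transition state, and by the excess of acetone that keeps the aldolate populated.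

Step 6
Reactants: 10 6,7-dimethoxy-2,2,5-trimethylchroman-4-one
Product: 11 7-hydroxy-6-methoxy-2,2,5-trimethylchroman-4-one
Conditions: LiCl (4 equiv), DMF, 140 °C; aqueous HCl work-up
Reagents that add atoms: none
Why: Chloride attacks the methyl carbon only of the C-7 ether, whose phenoxide is stabilised by the para ketone (nucleophilic dealkylation of an activated aryl methyl ether), while the C-6 ether is not activated and the non-basic medium should spare the chromanone ring.

Step 7
Reactants: 12 1-fluoro-3-methoxy-5-methylbenzene
Product: 13 2-bromo-1-fluoro-5-methoxy-3-methylbenzene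
Conditions: NBS, MeCN, 0 °C to rt
Reagents that add atoms: N-bromosuccinimide, O=C1CCC(=O)N1Br
Why: Electrophilic bromination of an anisole in acetonitrile should go para to the methoxy group, the position between fluorine and methyl.

Step 8
Reactants: 13 2-bromo-1-fluoro-5-methoxy-3-methylbenzene
Product: 15 3-bromo-2-fluoro-6-methoxy-4-methylbenzaldehyde, via aryllithium 14 (not isolated)
Conditions: LiN(i-Pr)2, THF, −78 °C; DMF, −78 °C; aqueous HCl work-up
Reagents that add atoms: N,N-dimethylformamide, CN(C)C=O
Why: Directed ortho-metalation removes the most acidic ring proton, the one flanked by fluorine and methoxy, and the aryllithium 14 is formylated by DMF; the low temperature should prevent loss of LiF and bromine migration.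

Step 9
Reactants: 15 3-bromo-2-fluoro-6-methoxy-4-methylbenzaldehyde
Product: 16 benzyl 2-fluoro-3-formyl-4-methoxy-6-methylbenzoate
Conditions: Pd(OAc)2 (cat.), Xantphos, CO (1 atm), BnOH, Et3N, toluene, 90 °C
Reagents that add atoms: carbon monoxide, [C-]#[O+]; benzyl alcohol, OCc1ccccc1
Why: Palladium-catalysed alkoxycarbonylation (oxidative addition of zerovalent palladium into the C–Br bond, CO insertion, alcoholysis of the acylpalladium) should turn the bromide into the benzyl ester and leave the aldehyde and the C–F bond untouched.

Step 10
Reactants: 11 7-hydroxy-6-methoxy-2,2,5-trimethylchroman-4-one; 16 benzyl 2-fluoro-3-formyl-4-methoxy-6-methylbenzoate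
Product: 17 benzyl 3-formyl-4-methoxy-2-[(6-methoxy-2,2,5-trimethyl-4-oxochroman-7-yl)oxy]-6-methylbenzoate
Conditions: K2CO3, DMF, rt to 40 °C
Reagents that add atoms: none
Why: SNAr diaryl ether synthesis: the fluorine of 16 lies between a formyl and an ester group, both ortho, so the C-7 phenoxide of 11 should displace it under mild conditions at the only halogen present.

Step 11
Reactants: 17 benzyl 3-formyl-4-methoxy-2-[(6-methoxy-2,2,5-trimethyl-4-oxochroman-7-yl)oxy]-6-methylbenzoate
Product: 18 3-formyl-4-hydroxy-2-[(6-hydroxy-2,2,5-trimethyl-4-oxochroman-7-yl)oxy]-6-methylbenzoic acid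
Conditions: BBr3 (excess), CH2Cl2, −78 °C to rt; H2O work-up
Reagents that add atoms: none
Why: Lewis acid dealkylation should cleave the benzyl ester, the methoxy group ortho to the formyl group (chelation) and the flanked C-6 methoxy group, while the diaryl ether and the vinylogous-ester oxygen of the pyranone are much less basic and should remain.

Step 12
Reactants: 18 3-formyl-4-hydroxy-2-[(6-hydroxy-2,2,5-trimethyl-4-oxochroman-7-yl)oxy]-6-methylbenzoic acid
Product: 19 mollicellin B
Conditions: DCC, DMAP (cat.), CH2Cl2–THF, high dilution, 0 °C to rt
Reagents that add atoms: none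
Why: Carbodiimide activation of the acid (Steglich-type lactonisation) should be followed by seven-membered ring closure with the C-6 hydroxyl of ring B, the only phenol within reach, while the ring A phenol is hydrogen-bonded to the formyl group and cannot reach its own carboxyl.

**Compound list**

1 | 4-fluoro-2-methylphenol | Cc1cc(F)ccc1O | starting material
2 | 5-fluoro-2-hydroxy-3-methylbenzaldehyde | Cc1cc(F)cc(C=O)c1O | intermediate
3 | 5-fluoro-2-hydroxy-3-methylphenyl formate (not isolated) | Cc1cc(F)cc(OC=O)c1O | intermediate
4 | 5-fluoro-3-methylbenzene-1,2-diol | Cc1cc(F)cc(O)c1O | intermediate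
5 | 5-fluoro-1,2-dimethoxy-3-methylbenzene | COc1cc(F)cc(C)c1OC | intermediate
6 | 1-(6-fluoro-3,4-dimethoxy-2-methylphenyl)ethan-1-one | CC(=O)c1c(C)c(OC)c(OC)cc1F | intermediate
7 | acetone | CC(C)=O | starting material
8 | potassium 1-(6-fluoro-3,4-dimethoxy-2-methylphenyl)ethen-1-olate (not isolated) | C=C([O-])c1c(C)c(OC)c(OC)cc1F.[K+] | intermediate
9 | potassium 4-(6-fluoro-3,4-dimethoxy-2-methylphenyl)-2-methyl-4-oxobutan-2-olate (not isolated) | CC(C)([O-])CC(=O)c1c(C)c(OC)c(OC)cc1F.[K+] | intermediate
10 | 6,7-dimethoxy-2,2,5-trimethylchroman-4-one | COc1cc2OC(C)(C)CC(=O)c2c(C)c1OC | intermediate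
11 | 7-hydroxy-6-methoxy-2,2,5-trimethylchroman-4-one | COc1c(O)cc2OC(C)(C)CC(=O)c2c1C | intermediate
12 | 1-fluoro-3-methoxy-5-methylbenzene | COc1cc(C)cc(F)c1 | starting material
13 | 2-bromo-1-fluoro-5-methoxy-3-methylbenzene | COc1cc(C)c(Br)c(F)c1 | intermediate
14 | (3-bromo-2-fluoro-6-methoxy-4-methylphenyl)lithium (not isolated) | COc1cc(C)c(Br)c(F)c1[Li] | intermediate
15 | 3-bromo-2-fluoro-6-methoxy-4-methylbenzaldehyde | COc1cc(C)c(Br)c(F)c1C=O | intermediate
16 | benzyl 2-fluoro-3-formyl-4-methoxy-6-methylbenzoate | COc1cc(C)c(C(=O)OCc2ccccc2)c(F)c1C=O | intermediate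
17 | benzyl 3-formyl-4-methoxy-2-[(6-methoxy-2,2,5-trimethyl-4-oxochroman-7-yl)oxy]-6-methylbenzoate | COc1cc(C)c(C(=O)OCc2ccccc2)c(Oc2cc3OC(C)(C)CC(=O)c3c(C)c2OC)c1C=O | intermediate
18 | 3-formyl-4-hydroxy-2-[(6-hydroxy-2,2,5-trimethyl-4-oxochroman-7-yl)oxy]-6-methylbenzoic acid | Cc1cc(O)c(C=O)c(Oc2cc3OC(C)(C)CC(=O)c3c(C)c2O)c1C(=O)O | intermediate
19 | mollicellin B (depsidone: ring A with methyl, hydroxyl and formyl groups, joined by ester and ether bridges to the 2,2,5-trimethylchroman-4-one ring B) | Cc1cc(O)c(C=O)c2c1C(=O)Oc1c(cc3c(c1C)C(=O)CC(C)(C)O3)O2 | target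

**Step count**

Total: 12 steps. Longest linear sequence: 9 steps (steps 1 to 6, then 10 to 12).

**Steps most likely to fail**

Step 5 (proposed new method). Retro-aldol return of the aldolate may outpace the ring closure, because the carbonyl is twisted by its two ortho neighbours and the ring is electron-rich. Dehydration to the enone or attack of outside alkoxides on the C–F bond may also compete. The fallback uses known chemistry and takes the ring oxygen from the arene instead of from acetone. It sets out from 6. Sodium methoxide in MeOH–DMSO at 80 °C should displace the fluoride ortho to the ketone and give 1-(3,4,6-trimethoxy-2-methylphenyl)ethan-1-one F1. BCl3 in CH2Cl2 at −78 to 0 °C should then cleave only the methoxy group chelated to the ketone and give 1-(6-hydroxy-3,4-dimethoxy-2-methylphenyl)ethan-1-one F2. A Kabbe condensation of F2 with acetone and pyrrolidine in refluxing methanol (enamine aldol condensation, then oxa-Michael closure) returns to the route at 10.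

Step 6. The dealkylation may stall or lose its preference for the C-7 ether, and prolonged heating in DMF may release dimethylamine that attacks the ketone. The fallback separates the two oxygens by phenol acidity instead of by ether reactivity. It sets out from 10. BBr3 in CH2Cl2 should cleave both ethers to 6,7-dihydroxy-2,2,5-trimethylchroman-4-one F3. Benzyl bromide (one equivalent) with KHCO3 in DMF should alkylate the more acidic hydroxyl para to the ketone and give 7-(benzyloxy)-6-hydroxy-2,2,5-trimethylchroman-4-one F4. MeI and K2CO3 then give 7-(benzyloxy)-6-methoxy-2,2,5-trimethylchroman-4-one F5. Hydrogenolysis over palladium on carbon (H2, EtOAc) returns to the route at 11.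

Step 4. Acylation may take place at the other open position (ortho to methoxy, between methoxy and fluorine), or AlCl3 may cleave a methyl ether. The fallback replaces electrophilic substitution by directed metalation with a silicon block. It sets out from 5. LiN(i-Pr)2 with Me3SiCl present in THF at −78 °C should silylate the most acidic position, between methoxy and fluorine, and give (6-fluoro-2,3-dimethoxy-4-methylphenyl)trimethylsilane F6. s-BuLi and TMEDA at −78 °C should then lithiate the only remaining position ortho to fluorine, and N-methoxy-N-methylacetamide should give 1-[6-fluoro-3,4-dimethoxy-2-methyl-5-(trimethylsilyl)phenyl]ethan-1-one F7. Protodesilylation with CF3CO2H in CH2Cl2 returns to the route at 6.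

**Further compounds**

F1 | step 5 | 1-(3,4,6-trimethoxy-2-methylphenyl)ethan-1-one | CC(=O)c1c(C)c(OC)c(OC)cc1OC
F2 | step 5 | 1-(6-hydroxy-3,4-dimethoxy-2-methylphenyl)ethan-1-one | CC(=O)c1c(C)c(OC)c(OC)cc1O
F3 | step 6 | 6,7-dihydroxy-2,2,5-trimethylchroman-4-one | Cc1c(O)c(O)cc2OC(C)(C)CC(=O)c12
F4 | step 6 | 7-(benzyloxy)-6-hydroxy-2,2,5-trimethylchroman-4-one | Cc1c(O)c(OCc3ccccc3)cc2OC(C)(C)CC(=O)c12
F5 | step 6 | 7-(benzyloxy)-6-methoxy-2,2,5-trimethylchroman-4-one | COc1c(OCc3ccccc3)cc2OC(C)(C)CC(=O)c2c1C
F6 | step 4 | (6-fluoro-2,3-dimethoxy-4-methylphenyl)trimethylsilane | COc1c(OC)c(C)cc(F)c1[Si](C)(C)C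
F7 | step 4 | 1-[6-fluoro-3,4-dimethoxy-2-methyl-5-(trimethylsilyl)phenyl]ethan-1-one | CC(=O)c1c(C)c(OC)c(OC)c([Si](C)(C)C)c1F
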